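## Structural features

The target 18 is a 1-aryl-1,2-dihydronaphthalene. Aromatic ring A (C4a–C8a, methoxy on C6, hydroxyl on C7) is fused to the partly saturated ring B (C1–C4), and a 4-hydroxy-3-methoxyphenyl group sits on C1. Ring B carries three functionalised carbons in a row: the diaryl methine C1, C2 with its acetoxymethyl arm, and C3 with the formyl group. C3 is doubly bonded to C4, so the enal is conjugated with ring A. The only stereocentres are C1 (S) and C2 (R); they are neighbours, and aryl and acetoxymethyl are trans. The fragile groups are the enal, the base-labile primary acetate, the two electron-rich free phenols, and the dihydronaphthalene, which is one dehydrogenation away from a naphthalene. The real difficulty is to set the C1/C2 pair in absolute terms and then place the formyl group and the C3=C4 double bond regiospecifically without epimerising C2, expelling the oxygen substituent on the C2 arm or aromatising ring B. The plan exploits the fact that ring B without C4 is a trans-2,3-disubstituted indan-1-one whose carbonyl carbon is C3. Inserting one carbon between C3 and ring A carbon C4a gives a 2-tetralone whose ketone sits where the formyl group must go and whose new benzylic CH2 (C4) fixes the direction of enolisation.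

## Logic of the disconnections

**18 from 17.** The two phenolic O–Si bonds are cut last. Free guaiacol-type phenols would be deprotonated by the amide bases and would interfere with the palladium steps, so both stay silylated throughout. Nothing is gained in skeleton, but every earlier step runs on a non-acidic substrate. The forward step must spare the acetate and the enal, which calls for buffered fluoride.

**17 from 16.** The C3–CHO bond is cut. The formyl carbon is the only ring B carbon a 2-tetralone lacks, and a vinyl triflate at C3 accepts it with the C3=C4 double bond already in place. Two problems (aldehyde position, alkene position) reduce to one enol derivative. The forward carbonylation must outrun simple reduction of the C–O bond.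

**16 from 15.** The C3–O bond of the enol triflate is cut back to the C3 ketone. The simplification is the loss of the double bond. The forward step must enolise toward benzylic C4 and not toward C2, so that C2 keeps its configuration and its acetoxymethyl group.

**15 from 12 and 13.** C3–C4 and C4–C4a are cut and C4 is excised. What remains is the five-membered ketone 12, on which C1 and C2 are far easier to set and whose carbonyl carbon is C3 by construction; the one carbon comes from 13. The forward step must make ring A carbon C4a migrate in preference to C2, and must insert only once.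

**12 from 11.** The acyl C–O bond of the acetate is cut. Carrying the ester of the target from this point on means the primary hydroxyl needs no separate protecting group and no late exchange. The forward acylation must be mild enough not to eliminate the β-oxygen.

**11 from 10.** The bond from indanone C2 (target C2) to the CH2OH carbon is cut, an aldol disconnection with a one-carbon electrophile. One stereocentre disappears. The forward step must add once only and anti to the neighbouring aryl group.

**10 from 9.** The bond between ring A carbon C8a and C1 is cut. This is the bond an arylpalladium species makes when it adds to the β-carbon of an enone. The ring and the last stereocentre are removed, leaving an acyclic bromo enone. The forward step must choose one enone face and end by hydride delivery, not by β-hydride elimination.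

**9 from 4 and 6.** The enone Cα=Cβ bond (target C2–C1) is cut. The molecule divides into two aromatic halves of similar size, which makes the route convergent. The forward condensation must avoid hydroxide, which would strip the aryl silyl ethers.

**4 from 3, 2 and 1.** The C–CH3 bond of the ketone and the O–Si bond are cut. 1 already carries bromine on the correct ring carbon, para to the methoxy group. The forward Grignard addition must not exchange with the aryl bromide.

**6 from 5.** The O–Si bond is cut; a simple silylation.

## Other disconnections considered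

**Alternative 1:** The cut is the C4–C4a bond. In the forward sense the ring A bromide A2, which carries C1 and C2 as an open chain ending in a 2-substituted acrolein, would add to zerovalent palladium. A 6-endo carbopalladation at the terminal methylene, then β-hydride elimination of a C4 hydrogen, would give A1, which is the same compound as 17.
- In its favour: the enal arrives intact, and the ring expansion, triflation and formylation all become unnecessary. After the ring closure it is the better plan by three steps. In the final deprotection the two plans are equal.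
- Against it: C1 and C2 must be set anti on an open chain, without the ring that makes trans the easy outcome in 10 to 12. A2 is an α-substituted acrolein prone to polymerisation and conjugate addition. The tertiary alkylpalladium intermediate can also lose the C2 hydrogen, which would destroy that stereocentre.
- Comparison: structurally both plans keep ring A intact and close ring B. Mechanistically this is a ring closure whose regiochemistry (endo versus exo, C4–H versus C2–H elimination) is less secure than a migration governed by migratory aptitude. In overall step count it is probably no shorter once A2 has been built with both stereocentres.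

**Alternative 2:** The cuts are C1–C2 and C3–C4. Irradiation of the benzylbenzaldehyde A4 in the presence of the enal A5 would lead, through photoenolisation and [4+2] addition, to the hydroxytetralin A3. Dehydration across C3–C4 and desilylation would follow.
- In its favour: it is the most convergent plan. Two C–C bonds, ring B and the C1/C2 relationship arise in one step from two simple pieces, and the formyl group needs no separate introduction. In step economy it is clearly the better plan.
- Against it: it gives a racemate unless a chiral Lewis acid can bind the diene precursor, and A4 offers no chelating group beside the aldehyde. The trans C1/C2 outcome depends both on the geometry of the aryl-substituted photoenol and on endo addition. A5 can isomerise or undergo its own photochemistry.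
- Comparison: in relative stereocontrol the two plans are roughly equal in rationale, one relying on a pericyclic transition state and the other on thermodynamic trans preference. In absolute stereocontrol the chosen plan is the stronger, because C1 is set by a catalytic asymmetric reaction type established for 3-arylindanones.

**Alternative 3:** The cuts are C5–C6 and C4a–C8a, so ring A itself is taken apart. Heating the pyrone A7, whose side chain carries C1 to C4 and ends in a terminal alkyne, would bring about intramolecular [4+2] addition. Decarboxylative cycloreversion would then give A6, one desilylation from the target.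
- In its favour: the substitution pattern of ring A is fixed by the pyrone, with no aromatic regiochemistry question. The alkyne conjugated to the enal is well matched to an electron-rich pyrone. The enal and both stereocentres pass through untouched, and the product is as close to the target as 17 is; on that last point the plans are equal.
- Against it: A7 is a long linear target in itself. It needs a cis enynal (a sensitive acceptor) and an open-chain C1/C2 pair, and C1 sits on the pyrone at a position whose hydrogen is vinylogously acidic, so its configuration is at risk. The 4-silyloxypyrone is also easily desilylated.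
- Comparison: structurally this is the only plan that builds ring A, which the target does not require since both aromatic rings are cheap vanillin-type units. Mechanistically the cycloaddition is the more predictable event, but step economy and stereochemical security before the key step favour the chosen plan.

Key step: step 9

**Assumptions and corrections**
- Assumption: the (R)-configured bisphosphine in step 6 is taken to deliver the (S)-configured centre of 10. If the sense of induction is the opposite, the (S)-ligand is used and nothing else changes.
- Correction to the aryl bromide: bromination of the free 4-hydroxy-3-methoxyaryl ketone would go ortho to the hydroxyl, the wrong carbon for the ring closure. Bromine is therefore bought in place in 1 (6-bromovanillin), where it is para to the methoxy group, and the acetyl group is built from the aldehyde.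
- Precursor design: the connectivity and configuration of the indanone and of the 2-tetralone were checked against 18 and are kept, (2S,3S) and (3S,4S) in their own numbering. The phenols are held as triisopropylsilyl ethers (more robust than tert-butyldimethylsilyl toward amide bases, hot amine and the Lewis acid). The primary alcohol carries the acetate of the target from step 8, which removes a late deprotection and acetylation.
- Numbering: target numbering (C1–C4, C4a–C8a) is used in the discussion; compound names use the numbering of their own ring system.

## Route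

Step 1
Reactants: 1 2-bromo-4-hydroxy-5-methoxybenzaldehyde (6-bromovanillin)
Product: 2 2-bromo-5-methoxy-4-(triisopropylsilyloxy)benzaldehyde
Conditions: TIPSCl, imidazole, DMF, rt
Reagents that add atoms: chlorotriisopropylsilane, CC(C)[Si](Cl)(C(C)C)C(C)C
Why: Imidazole-promoted O-silylation of the phenol removes the acidic proton before the Grignard step; the bulky aryl triisopropylsilyl ether should survive every later step and fall only to fluoride.

Step 2
Reactants: 2 2-bromo-5-methoxy-4-(triisopropylsilyloxy)benzaldehyde
Product: 3 1-[2-bromo-5-methoxy-4-(triisopropylsilyloxy)phenyl]ethanol (racemic)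
Conditions: MeMgBr, THF, −78 → 0 °C; aq. NH4Cl
Reagents that add atoms: methylmagnesium bromide, C[Mg]Br
Why: Grignard 1,2-addition to the aldehyde; MeMgBr does not undergo halogen–magnesium exchange with the aryl bromide at this temperature, and the racemic carbinol centre is removed in step 3.

Step 3
Reactants: 3 1-[2-bromo-5-methoxy-4-(triisopropylsilyloxy)phenyl]ethanol (racemic)
Product: 4 1-[2-bromo-5-methoxy-4-(triisopropylsilyloxy)phenyl]ethanone
Conditions: Dess–Martin periodinane, NaHCO3, CH2Cl2, 0 °C → rt
Reagents that add atoms: none
Why: Dess–Martin oxidation of the secondary benzylic alcohol under buffered, near-neutral conditions that leave the aryl silyl ether and the bromide alone.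

Step 4
Reactants: 5 vanillin (4-hydroxy-3-methoxybenzaldehyde)
Product: 6 3-methoxy-4-(triisopropylsilyloxy)benzaldehyde
Conditions: TIPSCl, imidazole, DMF, rt
Reagents that add atoms: chlorotriisopropylsilane, CC(C)[Si](Cl)(C(C)C)C(C)C
Why: Same O-silylation as in step 1; the non-enolisable aldehyde is then ready as the electrophile of the aldol step.

Step 5
Reactants: 4 1-[2-bromo-5-methoxy-4-(triisopropylsilyloxy)phenyl]ethanone; 6 3-methoxy-4-(triisopropylsilyloxy)benzaldehyde
Product: 9 (E)-1-[2-bromo-5-methoxy-4-(triisopropylsilyloxy)phenyl]-3-[3-methoxy-4-(triisopropylsilyloxy)phenyl]prop-2-en-1-one, via β-hydroxy ketone 7 (not isolated), via mesylate 8 (not isolated)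
Conditions: LiN(SiMe3)2, THF, −78 °C; 6, −78 °C; MsCl, Et3N, −78 °C → rt
Reagents that add atoms: none
Why: Directed aldol condensation: the lithium enolate of 4 adds to 6, the aldolate is mesylated in the flask and E1cB elimination gives the conjugated (E)-enone; hydroxide, which would cleave the aryl silyl ethers under Claisen–Schmidt conditions, is avoided.

Step 6
Reactants: 9 (E)-1-[2-bromo-5-methoxy-4-(triisopropylsilyloxy)phenyl]-3-[3-methoxy-4-(triisopropylsilyloxy)phenyl]prop-2-en-1-one
Product: 10 (3S)-6-methoxy-3-[3-methoxy-4-(triisopropylsilyloxy)phenyl]-5-(triisopropylsilyloxy)-2,3-dihydro-1H-inden-1-one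
Conditions: Pd(OAc)2 (5 mol %), (R)-3,5-Xyl-MeO-BIPHEP (6 mol %), iPr2NEt, ethylene glycol–DMF, 90 °C
Reagents that add atoms: none
Why: Asymmetric intramolecular reductive Heck reaction: zerovalent palladium inserts into the C–Br bond, the cationic arylpalladium bearing the chiral bisphosphine adds to the enone β-carbon (enantio-determining, setting target C1), and the palladium enolate is protonated; the amine returns divalent palladium to zerovalent palladium, and the glycol assists bromide dissociation.

Step 7
Reactants: 10 (3S)-6-methoxy-3-[3-methoxy-4-(triisopropylsilyloxy)phenyl]-5-(triisopropylsilyloxy)-2,3-dihydro-1H-inden-1-one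
Product: 11 (2S,3S)-2-(hydroxymethyl)-6-methoxy-3-[3-methoxy-4-(triisopropylsilyloxy)phenyl]-5-(triisopropylsilyloxy)-2,3-dihydro-1H-inden-1-one (trans)
Conditions: LiN(SiMe3)2, THF, −78 °C; HCHO (monomeric, THF solution from cracked paraformaldehyde), −78 °C; AcOH, −78 °C
Reagents that add atoms: formaldehyde, C=O
Why: Aldol hydroxymethylation of the kinetic lithium enolate; formaldehyde approaches the planar enolate on the face anti to the C3 aryl group, giving the trans isomer, which is also the thermodynamically preferred one, and the cold acidic quench prevents retro-aldol or dehydration.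

Step 8
Reactants: 11 (2S,3S)-2-(hydroxymethyl)-6-methoxy-3-[3-methoxy-4-(triisopropylsilyloxy)phenyl]-5-(triisopropylsilyloxy)-2,3-dihydro-1H-inden-1-one
Product: 12 (2S,3S)-2-(acetoxymethyl)-6-methoxy-3-[3-methoxy-4-(triisopropylsilyloxy)phenyl]-5-(triisopropylsilyloxy)-2,3-dihydro-1H-inden-1-one (trans)
Conditions: Ac2O, pyridine, CH2Cl2, 0 °C
Reagents that add atoms: acetic anhydride, CC(=O)OC(C)=O
Why: O-acetylation of the primary alcohol installs the ester of the target; pyridine at 0 °C is too weak a base to trigger β-elimination of the new acetate.

Step 9
Reactants: 12 (2S,3S)-2-(acetoxymethyl)-6-methoxy-3-[3-methoxy-4-(triisopropylsilyloxy)phenyl]-5-(triisopropylsilyloxy)-2,3-dihydro-1H-inden-1-one; 13 trimethylsilyldiazomethane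
Product: 15 (3S,4S)-3-(acetoxymethyl)-7-methoxy-4-[3-methoxy-4-(triisopropylsilyloxy)phenyl]-6-(triisopropylsilyloxy)-3,4-dihydronaphthalen-2(1H)-one, via α-trimethylsilyl ketone 14 (not isolated)
Conditions: 13 (hexane solution), BF3·OEt2, CH2Cl2, −78 → −20 °C; then 1 M HCl, THF, 0 °C
Reagents that add atoms: trimethylsilyldiazomethane 13, C[Si](C)(C)C=[N+]=[N-]
Why: BF3 binds the ketone oxygen of 12 and the nucleophilic diazo carbon of 13 adds to the carbonyl carbon (C3), giving a β-oxido diazonium betaine. Loss of N2 is coupled to a 1,2-shift of ring A carbon C4a from C3 to the diazo carbon, which thereby becomes C4 and forms the C3–C4 and C4–C4a bonds; the closest known reaction type is the Lewis acid-promoted diazoalkane homologation of aryl ketones (Tiffeneau–Demjanov-type ring expansion), by which indan-1-ones are converted into 2-tetralones. Ring B is closed by one-atom expansion of the five-membered ring, not by a cyclisation, so no ring-closure mode in the Baldwin sense is involved. No stereocentre is created: C1 and C2 are spectators, the migrating carbon is sp2, and the silyl-bearing carbon of 14 becomes a CH2 group when dilute acid protodesilylates it to 15. The step needs aryl instead of alkyl migration; the silyloxy group para to C4a makes that carbon the better migrating group, while C2 is tertiary, crowded and carries an electron-withdrawing acetoxymethyl group. It also needs homologation instead of epoxide closure, which the BF3-bound, weakly nucleophilic oxygen favours. A second insertion is held back because the first-formed product is the hindered α-silyl ketone 14 (or its silyl enol ether), not a free ketone. C2 is α to the new carbonyl group, but its trans relationship to the C1 aryl group is also the stable one, so enolisation on work-up cannot erode it.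

Step 10
Reactants: 15 (3S,4S)-3-(acetoxymethyl)-7-methoxy-4-[3-methoxy-4-(triisopropylsilyloxy)phenyl]-6-(triisopropylsilyloxy)-3,4-dihydronaphthalen-2(1H)-one
Product: 16 [(1S,2S)-6-methoxy-1-[3-methoxy-4-(triisopropylsilyloxy)phenyl]-7-(triisopropylsilyloxy)-3-(trifluoromethanesulfonyloxy)-1,2-dihydronaphthalen-2-yl]methyl acetate
Conditions: KN(SiMe3)2, THF, −78 °C; PhNTf2, −78 → −40 °C
Reagents that add atoms: N-phenylbis(trifluoromethanesulfonimide), O=S(=O)(N(c1ccccc1)S(=O)(=O)C(F)(F)F)C(F)(F)F
Why: Regioselective enolate O-sulfonylation: the benzylic C4 hydrogens are far more acidic than the C2 hydrogen, so the conjugated C3–C4 enolate forms and is trapped as the enol triflate; C2 is not deprotonated, so it is neither epimerised nor induced to expel acetate.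

Step 11
Reactants: 16 [(1S,2S)-6-methoxy-1-[3-methoxy-4-(triisopropylsilyloxy)phenyl]-7-(triisopropylsilyloxy)-3-(trifluoromethanesulfonyloxy)-1,2-dihydronaphthalen-2-yl]methyl acetate
Product: 17 [(1S,2R)-3-formyl-6-methoxy-1-[3-methoxy-4-(triisopropylsilyloxy)phenyl]-7-(triisopropylsilyloxy)-1,2-dihydronaphthalen-2-yl]methyl acetate
Conditions: Pd(OAc)2 (5 mol %), dppp (5 mol %), CO (1 atm), Et3SiH, Et3N, DMF, 70 °C
Reagents that add atoms: carbon monoxide, [C-]#[O+]
Why: Palladium-catalysed reductive carbonylation (formylation) of a vinyl triflate: oxidative addition, CO insertion to the acylpalladium species, hydride transfer from Et3SiH and reductive elimination give the enal with the double bond fixed at C3=C4.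

Step 12
Reactants: 17 [(1S,2R)-3-formyl-6-methoxy-1-[3-methoxy-4-(triisopropylsilyloxy)phenyl]-7-(triisopropylsilyloxy)-1,2-dihydronaphthalen-2-yl]methyl acetate
Product: 18 [(1S,2R)-3-formyl-7-hydroxy-1-(4-hydroxy-3-methoxyphenyl)-6-methoxy-1,2-dihydronaphthalen-2-yl]methyl acetate (target)
Conditions: Bu4NF, AcOH, THF, 0 °C
Reagents that add atoms: none
Why: Fluoride cleavage of both aryl silyl ethers; acetic acid buffers the fluoride and the phenoxides, so the primary acetate and the enal should be left untouched.

## Compound list

1 | 2-bromo-4-hydroxy-5-methoxybenzaldehyde (6-bromovanillin) | COc1cc(C=O)c(Br)cc1O | starting material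
2 | 2-bromo-5-methoxy-4-(triisopropylsilyloxy)benzaldehyde | COc1cc(C=O)c(Br)cc1O[Si](C(C)C)(C(C)C)C(C)C | intermediate
3 | 1-[2-bromo-5-methoxy-4-(triisopropylsilyloxy)phenyl]ethanol (racemic) | COc1cc(C(C)O)c(Br)cc1O[Si](C(C)C)(C(C)C)C(C)C | intermediate
4 | 1-[2-bromo-5-methoxy-4-(triisopropylsilyloxy)phenyl]ethanone | COc1cc(C(C)=O)c(Br)cc1O[Si](C(C)C)(C(C)C)C(C)C | intermediate
5 | vanillin | COc1cc(C=O)ccc1O | starting material
6 | 3-methoxy-4-(triisopropylsilyloxy)benzaldehyde | COc1cc(C=O)ccc1O[Si](C(C)C)(C(C)C)C(C)C | intermediate
7 | 1-[2-bromo-5-methoxy-4-(triisopropylsilyloxy)phenyl]-3-hydroxy-3-[3-methoxy-4-(triisopropylsilyloxy)phenyl]propan-1-one (racemic, present as its lithium alkoxide) | COc1cc(C(O)CC(=O)c2cc(OC)c(O[Si](C(C)C)(C(C)C)C(C)C)cc2Br)ccc1O[Si](C(C)C)(C(C)C)C(C)C | intermediate (not isolated)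
8 | methanesulfonate of 7 | COc1cc(C(OS(C)(=O)=O)CC(=O)c2cc(OC)c(O[Si](C(C)C)(C(C)C)C(C)C)cc2Br)ccc1O[Si](C(C)C)(C(C)C)C(C)C | intermediate (not isolated)
9 | (E)-1-[2-bromo-5-methoxy-4-(triisopropylsilyloxy)phenyl]-3-[3-methoxy-4-(triisopropylsilyloxy)phenyl]prop-2-en-1-one | COc1cc(/C=C/C(=O)c2cc(OC)c(O[Si](C(C)C)(C(C)C)C(C)C)cc2Br)ccc1O[Si](C(C)C)(C(C)C)C(C)C | intermediate
10 | (3S)-6-methoxy-3-[3-methoxy-4-(triisopropylsilyloxy)phenyl]-5-(triisopropylsilyloxy)-2,3-dihydro-1H-inden-1-one | COc1cc([C@H]2c3cc(O[Si](C(C)C)(C(C)C)C(C)C)c(OC)cc3C(=O)C2)ccc1O[Si](C(C)C)(C(C)C)C(C)C | intermediate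
11 | (2S,3S)-2-(hydroxymethyl)-6-methoxy-3-[3-methoxy-4-(triisopropylsilyloxy)phenyl]-5-(triisopropylsilyloxy)-2,3-dihydro-1H-inden-1-one | COc1cc([C@H]2c3cc(O[Si](C(C)C)(C(C)C)C(C)C)c(OC)cc3C(=O)[C@@H]2CO)ccc1O[Si](C(C)C)(C(C)C)C(C)C | intermediate
12 | (2S,3S)-2-(acetoxymethyl)-6-methoxy-3-[3-methoxy-4-(triisopropylsilyloxy)phenyl]-5-(triisopropylsilyloxy)-2,3-dihydro-1H-inden-1-one | COc1cc([C@H]2c3cc(O[Si](C(C)C)(C(C)C)C(C)C)c(OC)cc3C(=O)[C@@H]2COC(C)=O)ccc1O[Si](C(C)C)(C(C)C)C(C)C | intermediate (precursor of the key step)
13 | trimethylsilyldiazomethane | C[Si](C)(C)C=[N+]=[N-] | starting material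
14 | (3S,4S)-3-(acetoxymethyl)-7-methoxy-4-[3-methoxy-4-(triisopropylsilyloxy)phenyl]-6-(triisopropylsilyloxy)-1-(trimethylsilyl)-3,4-dihydronaphthalen-2(1H)-one (either configuration at C1) | COc1cc([C@H]2c3cc(O[Si](C(C)C)(C(C)C)C(C)C)c(OC)cc3C([Si](C)(C)C)C(=O)[C@@H]2COC(C)=O)ccc1O[Si](C(C)C)(C(C)C)C(C)C | intermediate (not isolated)
15 | (3S,4S)-3-(acetoxymethyl)-7-methoxy-4-[3-methoxy-4-(triisopropylsilyloxy)phenyl]-6-(triisopropylsilyloxy)-3,4-dihydronaphthalen-2(1H)-one | COc1cc([C@H]2c3cc(O[Si](C(C)C)(C(C)C)C(C)C)c(OC)cc3CC(=O)[C@@H]2COC(C)=O)ccc1O[Si](C(C)C)(C(C)C)C(C)C | intermediate (product of the key step)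
16 | [(1S,2S)-6-methoxy-1-[3-methoxy-4-(triisopropylsilyloxy)phenyl]-7-(triisopropylsilyloxy)-3-(trifluoromethanesulfonyloxy)-1,2-dihydronaphthalen-2-yl]methyl acetate | COc1cc([C@H]2c3cc(O[Si](C(C)C)(C(C)C)C(C)C)c(OC)cc3C=C(OS(=O)(=O)C(F)(F)F)[C@@H]2COC(C)=O)ccc1O[Si](C(C)C)(C(C)C)C(C)C | intermediate
17 | [(1S,2R)-3-formyl-6-methoxy-1-[3-methoxy-4-(triisopropylsilyloxy)phenyl]-7-(triisopropylsilyloxy)-1,2-dihydronaphthalen-2-yl]methyl acetate | COc1cc([C@H]2c3cc(O[Si](C(C)C)(C(C)C)C(C)C)c(OC)cc3C=C(C=O)[C@@H]2COC(C)=O)ccc1O[Si](C(C)C)(C(C)C)C(C)C | intermediate
18 | [(1S,2R)-3-formyl-7-hydroxy-1-(4-hydroxy-3-methoxyphenyl)-6-methoxy-1,2-dihydronaphthalen-2-yl]methyl acetate | COc1cc([C@H]2c3cc(O)c(OC)cc3C=C(C=O)[C@@H]2COC(C)=O)ccc1O | target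

## Step count and least certain steps

Total steps: 12. Longest linear sequence: 11 steps (steps 1–3 and 5–12); step 4 is a one-step side branch.

**Step 9 (key step).**
- Risk: competing migration of the alkyl carbon C2 (leading to a 1-tetralone skeleton), epoxide closure, or slow addition to the electron-rich, α-branched aryl ketone while the Lewis acid decomposes the diazo reagent. Acid-promoted loss of acetic acid from the β-acetoxy ketone is a further possibility.
- Fallback: sets out from 12 and returns at 15. Lombardo methylenation (Zn, CH2Br2, TiCl4, THF–CH2Cl2), which is non-basic and ketone-selective, should give the exocyclic alkene, the 1-methylidene analogue of 12, F1. Oxidative rearrangement of F1 with the hypervalent iodine reagent PhI(OH)OTs in aqueous methanol should then move ring A carbon C4a onto the former methylene carbon and release 15 after hydrolysis of the ketal. This is the known ring expansion of 1-methylidene benzocycloalkanes to 2-benzocycloalkanones.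

**Step 6.**
- Risk: poor facial selectivity if bromide stays on palladium and the neutral pathway takes over, simple hydrodebromination, or partial loss of an aryl silyl ether in the hot amine–glycol medium.
- Fallback: sets out from 9 and returns at 10. Miyaura borylation (PdCl2(dppf), B2pin2, KOAc, dioxane, 80 °C) should give the 2'-(pinacolboryl)chalcone F2. Asymmetric intramolecular 1,4-addition catalysed by monovalent rhodium ([Rh(C2H4)2Cl]2, chiral phosphoramidite such as MonoPhos, aq. K3PO4, toluene) should then close the ring to 10. Here the stereocentre is set by transmetalation from boron and enone insertion, not by a Heck-type pathway.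

**Step 7.**
- Risk: a second hydroxymethylation, retro-aldol or dehydration to the 2-methylidene ketone on warming, or incomplete conversion because monomeric formaldehyde repolymerises.
- Fallback: sets out from 10 and returns at 11. Silylation (Me3SiOTf, Et3N, CH2Cl2, 0 °C) should give the trimethylsilyl enol ether F3. A Mukaiyama aldol reaction with aqueous formaldehyde catalysed by Sc(OTf)3 in THF–water should then give 11, again trans because addition is anti to the aryl group and the product can equilibrate.

**Step 10.**
- Risk: intramolecular acyl transfer from the acetate to the enolate (Claisen-type), or β-elimination of acetate if the enolate equilibrates toward C2.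
- Fallback: sets out from 11 and returns at 16; the strong-base step is run on a silyl ether and the acetate is introduced afterwards.
  - Silylation of 11 (TBSCl, imidazole, DMF) gives the tert-butyldimethylsilyl ether F4.
  - Homologation as in step 9 gives, through the α-trimethylsilyl ketone F5 (not isolated), the silyloxymethyl 2-tetralone F6.
  - KN(SiMe3)2 and PhNTf2 give the enol triflate F7.
  - HCl (cat.) in MeOH–THF at 0 °C removes only the alkyl silyl ether to give the hydroxymethyl enol triflate F8.
  - Ac2O and pyridine give 16.

**Step 11.**
- Risk: hydride delivery to the vinylpalladium species before CO insertion, which would replace the triflate by hydrogen, or slow oxidative addition at the hindered C3.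
- Fallback: sets out from 16 and returns at 17. Stille coupling with Bu3SnCH2OH (Pd(PPh3)4, LiCl, dioxane, 90 °C) should give the 3-(hydroxymethyl) allylic alcohol F9. Allylic oxidation with MnO2 in CH2Cl2 should then give 17.

## Further compounds

F1 | step 9 | trans-2-(acetoxymethyl)-1-methylidene indane corresponding to 12 (C=O replaced by C=CH2) | COc1cc([C@H]2c3cc(O[Si](C(C)C)(C(C)C)C(C)C)c(OC)cc3C(=C)[C@@H]2COC(C)=O)ccc1O[Si](C(C)C)(C(C)C)C(C)C
F2 | step 6 | (E)-3-[3-methoxy-4-(triisopropylsilyloxy)phenyl]-1-[5-methoxy-2-(4,4,5,5-tetramethyl-1,3,2-dioxaborolan-2-yl)-4-(triisopropylsilyloxy)phenyl]prop-2-en-1-one | COc1cc(/C=C/C(=O)c2cc(OC)c(O[Si](C(C)C)(C(C)C)C(C)C)cc2B3OC(C)(C)C(C)(C)O3)ccc1O[Si](C(C)C)(C(C)C)C(C)C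
F3 | step 7 | trimethylsilyl enol ether of 10 (1-aryl-3-trimethylsilyloxy-1H-indene, configuration at the aryl-bearing carbon as in 10) | COc1cc([C@H]2c3cc(O[Si](C(C)C)(C(C)C)C(C)C)c(OC)cc3C(O[Si](C)(C)C)=C2)ccc1O[Si](C(C)C)(C(C)C)C(C)C
F4 | step 10 | tert-butyldimethylsilyl ether of 11 (trans) | COc1cc([C@H]2c3cc(O[Si](C(C)C)(C(C)C)C(C)C)c(OC)cc3C(=O)[C@@H]2CO[Si](C)(C)C(C)(C)C)ccc1O[Si](C(C)C)(C(C)C)C(C)C
F5 | step 10 | α-trimethylsilyl ketone from F4 (analogue of 14 with CH2OTBS, not isolated) | COc1cc([C@H]2c3cc(O[Si](C(C)C)(C(C)C)C(C)C)c(OC)cc3C([Si](C)(C)C)C(=O)[C@@H]2CO[Si](C)(C)C(C)(C)C)ccc1O[Si](C(C)C)(C(C)C)C(C)C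
F6 | step 10 | 2-tetralone analogue of 15 with CH2OTBS in place of CH2OAc (trans) | COc1cc([C@H]2c3cc(O[Si](C(C)C)(C(C)C)C(C)C)c(OC)cc3CC(=O)[C@@H]2CO[Si](C)(C)C(C)(C)C)ccc1O[Si](C(C)C)(C(C)C)C(C)C
F7 | step 10 | enol triflate analogue of 16 with CH2OTBS in place of CH2OAc | COc1cc([C@H]2c3cc(O[Si](C(C)C)(C(C)C)C(C)C)c(OC)cc3C=C(OS(=O)(=O)C(F)(F)F)[C@@H]2CO[Si](C)(C)C(C)(C)C)ccc1O[Si](C(C)C)(C(C)C)C(C)C
F8 | step 10 | enol triflate analogue of 16 with free CH2OH | COc1cc([C@H]2c3cc(O[Si](C(C)C)(C(C)C)C(C)C)c(OC)cc3C=C(OS(=O)(=O)C(F)(F)F)[C@@H]2CO)ccc1O[Si](C(C)C)(C(C)C)C(C)C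
F9 | step 11 | allylic alcohol analogue of 17 with CH2OH in place of CHO at C3 | COc1cc([C@H]2c3cc(O[Si](C(C)C)(C(C)C)C(C)C)c(OC)cc3C=C(CO)[C@@H]2COC(C)=O)ccc1O[Si](C(C)C)(C(C)C)C(C)C
A1 | alternative 1 | bis(triisopropylsilyl) ether of the target, identical with 17 | COc1cc([C@H]2c3cc(O[Si](C(C)C)(C(C)C)C(C)C)c(OC)cc3C=C(C=O)[C@@H]2COC(C)=O)ccc1O[Si](C(C)C)(C(C)C)C(C)C
A2 | alternative 1 | open-chain Heck precursor: 2-formyl-allyl unit on C2, ring A bromide at the future C4a, stereocentres as in A1 | COc1cc([C@H]([C@@H](COC(C)=O)C(=C)C=O)c2cc(O[Si](C(C)C)(C(C)C)C(C)C)c(OC)cc2Br)ccc1O[Si](C(C)C)(C(C)C)C(C)C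
A3 | alternative 2 | 1-aryl-2-(acetoxymethyl)-3-formyl-4-hydroxytetralin bis(tert-butyldimethylsilyl) ether (aryl, hydroxyl and formyl cis; acetoxymethyl trans) | COc1cc([C@H]2c3cc(O[Si](C)(C)C(C)(C)C)c(OC)cc3[C@@H](O)[C@@H](C=O)[C@@H]2COC(C)=O)ccc1O[Si](C)(C)C(C)(C)C
A4 | alternative 2 | 4-(tert-butyldimethylsilyloxy)-5-methoxy-2-[3-methoxy-4-(tert-butyldimethylsilyloxy)benzyl]benzaldehyde | COc1cc(Cc2cc(O[Si](C)(C)C(C)(C)C)c(OC)cc2C=O)ccc1O[Si](C)(C)C(C)(C)C
A5 | alternative 2 | (E)-4-acetoxybut-2-enal | CC(=O)OC/C=C/C=O
A6 | alternative 3 | bis(tert-butyldimethylsilyl) ether of the target | COc1cc([C@H]2c3cc(O[Si](C)(C)C(C)(C)C)c(OC)cc3C=C(C=O)[C@@H]2COC(C)=O)ccc1O[Si](C)(C)C(C)(C)C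
A7 | alternative 3 | 6-substituted 3-methoxy-4-(tert-butyldimethylsilyloxy)-2-pyrone whose side chain carries C1 (aryl), C2 (acetoxymethyl) and a cis 2-formyl-enyne ending in a terminal alkyne | COc1cc([C@H]([C@@H](COC(C)=O)/C(C=O)=C\C#C)c2cc(O[Si](C)(C)C(C)(C)C)c(OC)c(=O)o2)ccc1O[Si](C)(C)C(C)(C)C
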